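The target is cut at C12–C13. Ring C carries the C12 linker on C13 and a methyl group on C14, trans to each other and next to the quaternary C18. This vicinal pattern is the trace of a conjugate addition to a C13=C14–C15 enone followed by alkylation of the C14 enolate. One operation therefore joins a left-half alkylcopper reagent (rings A and B, C7=C8 in place) to the cis-fused enone of rings C and D, adds the C14 methyl and sets C13 and C14. Because both decalins are cis-fused and share one configuration (C3/C5/C10/C9 = C21/C17/C18/C13), a single enone, made by titanocene-mediated desymmetrising cyclisation of an epoxy dienone, supplies both halves.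

Key step: step 13

Remark: atom numbers follow the 8,14-secogammacerane (onocerane) skeleton: ring A C1–C5 and C10, ring B C5–C10, linker C11–C12, ring C C13–C18, ring D C17–C22. The SMILES is taken as written: H-5/CH3-10 and H-17/CH3-18 cis, each hydroxyl trans to its angular methyl, (3R,5S,9S,10R,13S,14R,17S,18R,21R). Where the descriptor of an untouched centre differs between compounds (C18 in 10, C9 in 12–14, C10 in 12–15, C14 in 27), only substituent priorities have changed.

Step 1
Reactants: 1 melonal (rac-2,6-dimethylhept-5-enal); 2 methyl vinyl ketone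
Product: 5 rac-4-methyl-4-(4-methylpent-3-en-1-yl)cyclohex-2-en-1-one, via pyrrolidine enamine 3 (not isolated), via keto aldehyde 4 (not isolated)
Conditions: pyrrolidine (1.1 equiv), toluene, reflux, Dean–Stark; then 2, 0 → 25 °C; then AcOH–NaOAc–H2O, reflux
Reagents that add atoms: none
Why: Stork enamine Michael addition to the enone followed by hydrolysis and intramolecular aldol condensation (Robinson-type annulation) is the standard way from an α-branched aldehyde to a 4,4-disubstituted cyclohexenone, the buffered hydrolysis should spare the trisubstituted alkene, and the racemic quaternary centre is of no consequence because it loses its stereogenicity in step 2.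

Step 2
Reactants: 5 rac-4-methyl-4-(4-methylpent-3-en-1-yl)cyclohex-2-en-1-one
Product: 6 4-methyl-4-(4-methylpent-3-en-1-yl)cyclohexa-2,5-dien-1-one
Conditions: 2-iodoxybenzoic acid (IBX, 2.5 equiv), DMSO, 75 °C
Reagents that add atoms: none
Why: IBX dehydrogenation of a ketone (enolisation, single-electron oxidation, loss of the reduced iodine reagent) is known to take cyclohexenones blocked at C4 on to cross-conjugated dienones, as with steroidal 4-en-3-ones, and should leave the isolated trisubstituted alkene alone; the product has no stereocentre because C4 now carries two identical enone arms.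

Step 3
Reactants: 6 4-methyl-4-(4-methylpent-3-en-1-yl)cyclohexa-2,5-dien-1-one
Product: 7 4-{2-[(2R)-3,3-dimethyloxiran-2-yl]ethyl}-4-methylcyclohexa-2,5-dien-1-one
Conditions: 1,2:4,5-di-O-isopropylidene-β-D-erythro-2,3-hexodiulo-2,6-pyranose (0.3 equiv), KHSO5 (as 2KHSO5·KHSO4·K2SO4), K2CO3, Bu4NHSO4 (cat.), MeCN–CH2(OMe)2/aq. Na2B4O7 buffer (pH 10.5), 0 °C
Reagents that add atoms: potassium peroxymonosulfate, [K+].[O-]S(=O)(=O)OO
Why: Shi epoxidation: the chiral dioxirane formed from the D-fructose-derived ketone transfers oxygen to the electron-rich trisubstituted alkene through the spiro transition state that gives the (R)-epoxide for alkenes of the type RCH2CH=CMe2 (future C21), while the electron-poor dienone double bonds should not react with the electrophilic oxidant.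

Step 4
Reactants: 7 4-{2-[(2R)-3,3-dimethyloxiran-2-yl]ethyl}-4-methylcyclohexa-2,5-dien-1-one
Product: 8 (4aR,7R,8aS)-7-hydroxy-4a,8,8-trimethyl-4a,5,6,7,8,8a-hexahydronaphthalen-2(1H)-one
Conditions: Cp2TiCl2 (0.2 equiv), Mn powder (2 equiv), 2,4,6-collidine hydrochloride (2.5 equiv), THF, 25 °C, slow addition of 7
Reagents that add atoms: none
Why: Titanocene-mediated reductive epoxide opening and radical cyclisation (Cp2TiCl, trivalent titanium, regenerated by Mn) gives the tertiary C22 radical, which closes 6-exo-trig onto the β-carbon C17 of the enone arm under the tether through a chair transition state with the bulky titanoxy group equatorial and the new bond axial on the dienone ring, so that the fusion must be cis (H-17 syn to the C18 methyl) and the (R)-carbinol selects the arm that makes C17 S and C18 R with the hydroxyl trans to the angular methyl; reduction of the α-keto radical to the titanium enolate and protonation by the collidinium salt leave the second enone arm intact.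

Step 5
Reactants: 8 (4aR,7R,8aS)-7-hydroxy-4a,8,8-trimethyl-4a,5,6,7,8,8a-hexahydronaphthalen-2(1H)-one
Product: 9 (4aR,7R,8aS)-7-[(tert-butyldimethylsilyl)oxy]-4a,8,8-trimethyl-4a,5,6,7,8,8a-hexahydronaphthalen-2(1H)-one
Conditions: TBSOTf, 2,6-lutidine, CH2Cl2, −78 → 0 °C
Reagents that add atoms: tert-butyldimethylsilyl trifluoromethanesulfonate, CC(C)(C)[Si](C)(C)OS(=O)(=O)C(F)(F)F
Why: Silylation of a hindered secondary alcohol with a silyl triflate and a non-nucleophilic base is routine and gives an ether that should withstand the organometallic, palladium, borane and enolate chemistry that follows.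

Step 6
Reactants: 9 (4aR,7R,8aS)-7-[(tert-butyldimethylsilyl)oxy]-4a,8,8-trimethyl-4a,5,6,7,8,8a-hexahydronaphthalen-2(1H)-one
Product: 10 (4aS,7R,8aS)-7-[(tert-butyldimethylsilyl)oxy]-3-iodo-4a,8,8-trimethyl-4a,5,6,7,8,8a-hexahydronaphthalen-2(1H)-one
Conditions: I2 (2 equiv), pyridine–CH2Cl2 (1:1), 0 → 25 °C
Reagents that add atoms: iodine, II
Why: α-Iodination of a cyclohexenone by reversible pyridine addition, iodination of the enolate and elimination (Baylis–Hillman-type activation) is well established for 4,4-disubstituted cyclohexenones and touches no stereocentre.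

Step 7
Reactants: 10 (4aS,7R,8aS)-7-[(tert-butyldimethylsilyl)oxy]-3-iodo-4a,8,8-trimethyl-4a,5,6,7,8,8a-hexahydronaphthalen-2(1H)-one
Product: 11 (4aR,7R,8aS)-7-[(tert-butyldimethylsilyl)oxy]-3,4a,8,8-tetramethyl-4a,5,6,7,8,8a-hexahydronaphthalen-2(1H)-one
Conditions: MeB(OH)2 (2 equiv), PdCl2(dppf) (5 mol %; dppf = 1,1'-bis(diphenylphosphino)ferrocene), K3PO4, 1,4-dioxane–H2O, 80 °C
Reagents that add atoms: methylboronic acid, CB(O)O
Why: Suzuki–Miyaura cross-coupling of the 2-iodoenone (oxidative addition of the electron-poor vinyl iodide to zerovalent palladium, transmetalation from the methylboronate, reductive elimination) places the future C8 methyl group on the enone α-carbon without creating a stereocentre.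

Step 8
Reactants: 11 (4aR,7R,8aS)-7-[(tert-butyldimethylsilyl)oxy]-3,4a,8,8-tetramethyl-4a,5,6,7,8,8a-hexahydronaphthalen-2(1H)-one
Product: 14 (4R,4aS,7R,8aS)-7-[(tert-butyldimethylsilyl)oxy]-4-ethenyl-3,4a,8,8-tetramethyl-1,4,4a,5,6,7,8,8a-octahydronaphthalen-2-yl trifluoromethanesulfonate, via trimethylsilyl enol ether 12 (not isolated), via lithium enolate 13 (not isolated)
Conditions: CH2=CHMgBr (1.5 equiv), CuBr·SMe2 (10 mol %), Me3SiCl (2 equiv), HMPA (2 equiv), THF, −78 → −40 °C; Et3N, pentane, filtration, evaporation; MeLi (1.1 equiv), THF, 0 → 25 °C; PhNTf2, −78 → 25 °C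
Reagents that add atoms: vinylmagnesium bromide, C=C[Mg]Br; N-phenylbis(trifluoromethanesulfonimide), O=S(=O)(N(c1ccccc1)S(=O)(=O)C(F)(F)F)C(F)(F)F
Why: Copper-catalysed, chlorosilane-accelerated 1,4-addition of the Grignard reagent should deliver the vinyl group to the enone β-carbon (future C9) on the convex face of the cis-fused bicycle, cis to the angular methyl, because the other face is screened by the gem-dimethyl carbon of the neighbouring ring, and the regiodefined enolate released from the silyl enol ether with MeLi is O-sulfonylated to an enol triflate that fixes the future C7=C8 position.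

Step 9
Reactants: 14 (4R,4aS,7R,8aS)-7-[(tert-butyldimethylsilyl)oxy]-4-ethenyl-3,4a,8,8-tetramethyl-1,4,4a,5,6,7,8,8a-octahydronaphthalen-2-yl trifluoromethanesulfonate
Product: 15 (1S,4aS,6R,8aS)-6-[(tert-butyldimethylsilyl)oxy]-1-ethenyl-2,5,5,8a-tetramethyl-1,4,4a,5,6,7,8,8a-octahydronaphthalene
Conditions: Pd(OAc)2 (5 mol %), PPh3 (10 mol %), HCO2H, Bu3N, DMF, 60 °C
Reagents that add atoms: none
Why: Palladium-catalysed formate reduction of an enol triflate (oxidative addition, formate exchange, decarboxylation to a palladium hydride, reductive elimination) replaces the triflate by hydrogen with the double bond fixed at C7=C8 and without touching C9 or the vinyl group.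

Step 10
Reactants: 15 (1S,4aS,6R,8aS)-6-[(tert-butyldimethylsilyl)oxy]-1-ethenyl-2,5,5,8a-tetramethyl-1,4,4a,5,6,7,8,8a-octahydronaphthalene
Product: 17 2-[(1S,4aS,6R,8aR)-6-[(tert-butyldimethylsilyl)oxy]-2,5,5,8a-tetramethyl-1,4,4a,5,6,7,8,8a-octahydronaphthalen-1-yl]ethan-1-ol, via B-alkyl-9-borabicyclononane 16 (not isolated)
Conditions: 9-BBN (1.5 equiv), THF, 0 → 25 °C; then aq. NaOH, H2O2, 0 → 25 °C
Reagents that add atoms: hydrogen peroxide, OO
Why: Anti-Markovnikov hydroboration–oxidation with the bulky dialkylborane is highly selective for the monosubstituted vinyl group over the trisubstituted ring alkene and should give the primary C12 alcohol without affecting any stereocentre.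

Step 11
Reactants: 17 2-[(1S,4aS,6R,8aR)-6-[(tert-butyldimethylsilyl)oxy]-2,5,5,8a-tetramethyl-1,4,4a,5,6,7,8,8a-octahydronaphthalen-1-yl]ethan-1-ol
Product: 18 (1S,4aS,6R,8aR)-1-(2-bromoethyl)-6-[(tert-butyldimethylsilyl)oxy]-2,5,5,8a-tetramethyl-1,4,4a,5,6,7,8,8a-octahydronaphthalene
Conditions: CBr4, PPh3, CH2Cl2, 0 °C
Reagents that add atoms: carbon tetrabromide, BrC(Br)(Br)Br
Why: The Appel reaction converts the unhindered primary alcohol into the bromide by SN2 displacement of the oxyphosphonium ion under near-neutral conditions that spare the silyl ether and the trisubstituted alkene.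

Step 12
Reactants: 18 (1S,4aS,6R,8aR)-1-(2-bromoethyl)-6-[(tert-butyldimethylsilyl)oxy]-2,5,5,8a-tetramethyl-1,4,4a,5,6,7,8,8a-octahydronaphthalene
Product: 19 bromo{2-[(1S,4aS,6R,8aR)-6-[(tert-butyldimethylsilyl)oxy]-2,5,5,8a-tetramethyl-1,4,4a,5,6,7,8,8a-octahydronaphthalen-1-yl]ethyl}magnesium (THF solution)
Conditions: Mg turnings (I2 crystal), THF, 40 °C; titrated and used directly
Reagents that add atoms: magnesium, [Mg]
Why: Insertion of magnesium into a primary alkyl bromide (Grignard reagent formation) is reliable here because the pent-4-enyl-type organometallic has no favourable cyclisation or elimination pathway and C9 is not involved.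

Step 13
Reactants: 19 left-half Grignard reagent; 9 right-half enone (4aR,7R,8aS)-7-[(tert-butyldimethylsilyl)oxy]-4a,8,8-trimethyl-4a,5,6,7,8,8a-hexahydronaphthalen-2(1H)-one; 20 iodomethane
Product: 24 (3R,5S,9S,10R,13S,14S,17S,18R,21R)-3,21-bis[(tert-butyldimethylsilyl)oxy]-8,14-secogammacer-7-en-15-one, via alkylcopper reagent 21 (not isolated), via C15 trimethylsilyl enol ether 22 (not isolated), via C15 lithium enolate 23 (not isolated)
Conditions: 19 (1.2 equiv), CuBr·SMe2 (1.2 equiv), THF, −78 → −40 °C; 9 (1.0 equiv), Me3SiCl (2.5 equiv), −78 → −30 °C; Et3N, pentane, filtration, evaporation; MeLi (1.1 equiv), THF, 0 → 25 °C; 20 (5 equiv), HMPA, −78 → 0 °C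
Reagents that add atoms: none
Why: The monovalent copper alkyl 21 forms a π-complex with enone 9 and, assisted by Me3SiCl, transfers its alkyl group to the β-carbon C13 (C12–C13 bond), the enolate being caught as silyl enol ether 22 with the double bond fixed at C14=C15; MeLi then cleaves the O–Si bond and lithium enolate 23 is C-methylated by iodomethane in an SN2 step (C14–CH3 bond). The closest known reaction type is the chlorosilane-accelerated conjugate addition of Grignard-derived organocopper reagents to 4,4-disubstituted cyclohexenones followed by regiospecific alkylation of the released enolate (three-component vicinal difunctionalisation); no ring is closed. C13 is controlled by the cis-fused bicycle: the concave face of C13 is blocked by C22 and its axial methyl group, so the copper reagent should enter on the convex face, cis to the C18 methyl and H-17 and anti to C19, giving 13S. C14 is controlled by the new C13 substituent: iodomethane approaches the enolate anti to the C12 chain, giving the 13,14-trans ketone (14S), which is also the diequatorial and thermodynamically preferred epimer. The step needs 1,4- over 1,2-addition and an enolate that stays at C14 and reacts at carbon; these are secured by the soft copper reagent with silyl trapping, by generating the enolate only from 22, and by excess iodomethane in a dipolar cosolvent at low temperature so that alkylation outruns proton transfer to C16. The same facial preference is tested beforehand on the same ring system in step 8.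

Step 14
Reactants: 24 (3R,5S,9S,10R,13S,14S,17S,18R,21R)-3,21-bis[(tert-butyldimethylsilyl)oxy]-8,14-secogammacer-7-en-15-one
Product: 25 (3R,5S,9S,10R,13S,14S,17S,18R,21R)-3,21-dihydroxy-8,14-secogammacer-7-en-15-one
Conditions: 48% aq. HF, MeCN–CH2Cl2, 25 → 40 °C
Reagents that add atoms: none
Why: Fluoride-driven cleavage of both silyl ethers (formation of the strong Si–F bond) should free the two equatorial carbinols without affecting the ketone, the alkene or any stereocentre.

Step 15
Reactants: 25 (3R,5S,9S,10R,13S,14S,17S,18R,21R)-3,21-dihydroxy-8,14-secogammacer-7-en-15-one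
Product: 27 (3R,5S,9S,10R,13S,14R,17S,18R,21R)-8,14-secogammacer-7-ene-3,21-diol (CNP0194061.2), via C15 hydrazone 26 (not isolated)
Conditions: N2H4·H2O, KOH, diethylene glycol, 130 °C; then removal of water and excess hydrazine by distillation, 200 °C
Reagents that add atoms: none
Why: Wolff–Kishner reduction (Huang–Minlon modification) converts the ketone through its hydrazone and base-induced loss of N2 into the C15 methylene group, tolerates free secondary alcohols and the unactivated alkene, and any base-induced equilibration at C14 can only favour the desired trans arrangement.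

Compound list
1 | melonal (rac-2,6-dimethylhept-5-enal) | CC(C)=CCCC(C)C=O | starting material
2 | methyl vinyl ketone (but-3-en-2-one) | CC(=O)C=C | starting material
3 | 1-(2,6-dimethylhepta-1,5-dien-1-yl)pyrrolidine (not isolated) | CC(C)=CCCC(C)=CN1CCCC1 | intermediate
4 | rac-2-methyl-2-(4-methylpent-3-en-1-yl)-5-oxohexanal (not isolated) | CC(C)=CCCC(C)(C=O)CCC(C)=O | intermediate
5 | rac-4-methyl-4-(4-methylpent-3-en-1-yl)cyclohex-2-en-1-one | CC(C)=CCCC1(C)C=CC(=O)CC1 | intermediate
6 | 4-methyl-4-(4-methylpent-3-en-1-yl)cyclohexa-2,5-dien-1-one | CC(C)=CCCC1(C)C=CC(=O)C=C1 | intermediate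
7 | 4-{2-[(2R)-3,3-dimethyloxiran-2-yl]ethyl}-4-methylcyclohexa-2,5-dien-1-one | CC1(C)O[C@@H]1CCC1(C)C=CC(=O)C=C1 | intermediate
8 | (4aR,7R,8aS)-7-hydroxy-4a,8,8-trimethyl-4a,5,6,7,8,8a-hexahydronaphthalen-2(1H)-one | C1=CC(=O)C[C@@H]2C(C)(C)[C@H](O)CC[C@@]21C | intermediate
9 | (4aR,7R,8aS)-7-[(tert-butyldimethylsilyl)oxy]-4a,8,8-trimethyl-4a,5,6,7,8,8a-hexahydronaphthalen-2(1H)-one (right-half enone) | C1=CC(=O)C[C@@H]2C(C)(C)[C@H](O[Si](C)(C)C(C)(C)C)CC[C@@]21C | intermediate
10 | (4aS,7R,8aS)-7-[(tert-butyldimethylsilyl)oxy]-3-iodo-4a,8,8-trimethyl-4a,5,6,7,8,8a-hexahydronaphthalen-2(1H)-one | C1=C(I)C(=O)C[C@@H]2C(C)(C)[C@H](O[Si](C)(C)C(C)(C)C)CC[C@@]21C | intermediate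
11 | (4aR,7R,8aS)-7-[(tert-butyldimethylsilyl)oxy]-3,4a,8,8-tetramethyl-4a,5,6,7,8,8a-hexahydronaphthalen-2(1H)-one | C1=C(C)C(=O)C[C@@H]2C(C)(C)[C@H](O[Si](C)(C)C(C)(C)C)CC[C@@]21C | intermediate
12 | (4R,4aS,7R,8aS)-7-[(tert-butyldimethylsilyl)oxy]-4-ethenyl-3,4a,8,8-tetramethyl-2-[(trimethylsilyl)oxy]-1,4,4a,5,6,7,8,8a-octahydronaphthalene (not isolated) | CC1=C(O[Si](C)(C)C)C[C@@H]2C(C)(C)[C@H](O[Si](C)(C)C(C)(C)C)CC[C@]2(C)[C@H]1C=C | intermediate
13 | lithium (4R,4aS,7R,8aS)-7-[(tert-butyldimethylsilyl)oxy]-4-ethenyl-3,4a,8,8-tetramethyl-1,4,4a,5,6,7,8,8a-octahydronaphthalen-2-olate (not isolated) | CC1=C(O[Li])C[C@@H]2C(C)(C)[C@H](O[Si](C)(C)C(C)(C)C)CC[C@]2(C)[C@H]1C=C | intermediate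
14 | (4R,4aS,7R,8aS)-7-[(tert-butyldimethylsilyl)oxy]-4-ethenyl-3,4a,8,8-tetramethyl-1,4,4a,5,6,7,8,8a-octahydronaphthalen-2-yl trifluoromethanesulfonate | CC1=C(OS(=O)(=O)C(F)(F)F)C[C@@H]2C(C)(C)[C@H](O[Si](C)(C)C(C)(C)C)CC[C@]2(C)[C@H]1C=C | intermediate
15 | (1S,4aS,6R,8aS)-6-[(tert-butyldimethylsilyl)oxy]-1-ethenyl-2,5,5,8a-tetramethyl-1,4,4a,5,6,7,8,8a-octahydronaphthalene | CC1=CC[C@@H]2C(C)(C)[C@H](O[Si](C)(C)C(C)(C)C)CC[C@]2(C)[C@H]1C=C | intermediate
16 | 9-{2-[(1S,4aS,6R,8aR)-6-[(tert-butyldimethylsilyl)oxy]-2,5,5,8a-tetramethyl-1,4,4a,5,6,7,8,8a-octahydronaphthalen-1-yl]ethyl}-9-borabicyclo[3.3.1]nonane (not isolated) | CC1=CC[C@@H]2C(C)(C)[C@H](O[Si](C)(C)C(C)(C)C)CC[C@]2(C)[C@H]1CCB1C2CCCC1CCC2 | intermediate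
17 | 2-[(1S,4aS,6R,8aR)-6-[(tert-butyldimethylsilyl)oxy]-2,5,5,8a-tetramethyl-1,4,4a,5,6,7,8,8a-octahydronaphthalen-1-yl]ethan-1-ol | CC1=CC[C@@H]2C(C)(C)[C@H](O[Si](C)(C)C(C)(C)C)CC[C@]2(C)[C@H]1CCO | intermediate
18 | (1S,4aS,6R,8aR)-1-(2-bromoethyl)-6-[(tert-butyldimethylsilyl)oxy]-2,5,5,8a-tetramethyl-1,4,4a,5,6,7,8,8a-octahydronaphthalene | CC1=CC[C@@H]2C(C)(C)[C@H](O[Si](C)(C)C(C)(C)C)CC[C@]2(C)[C@H]1CCBr | intermediate
19 | bromo{2-[(1S,4aS,6R,8aR)-6-[(tert-butyldimethylsilyl)oxy]-2,5,5,8a-tetramethyl-1,4,4a,5,6,7,8,8a-octahydronaphthalen-1-yl]ethyl}magnesium (left-half Grignard reagent) | CC1=CC[C@@H]2C(C)(C)[C@H](O[Si](C)(C)C(C)(C)C)CC[C@]2(C)[C@H]1CC[Mg]Br | intermediate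
20 | iodomethane | CI | starting material
21 | {2-[(1S,4aS,6R,8aR)-6-[(tert-butyldimethylsilyl)oxy]-2,5,5,8a-tetramethyl-1,4,4a,5,6,7,8,8a-octahydronaphthalen-1-yl]ethyl}copper (not isolated) | CC1=CC[C@@H]2C(C)(C)[C@H](O[Si](C)(C)C(C)(C)C)CC[C@]2(C)[C@H]1CC[Cu] | intermediate
22 | (3R,5S,9S,10R,13S,17S,18R,21R)-3,21-bis[(tert-butyldimethylsilyl)oxy]-15-[(trimethylsilyl)oxy]-27-nor-8,14-secogammacera-7,14-diene (not isolated) | CC1=CC[C@@H]2C(C)(C)[C@H](O[Si](C)(C)C(C)(C)C)CC[C@]2(C)[C@H]1CC[C@H]1C=C(O[Si](C)(C)C)C[C@@H]2C(C)(C)[C@H](O[Si](C)(C)C(C)(C)C)CC[C@@]21C | intermediate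
23 | lithium (3R,5S,9S,10R,13S,17S,18R,21R)-3,21-bis[(tert-butyldimethylsilyl)oxy]-27-nor-8,14-secogammacera-7,14-dien-15-olate (not isolated) | CC1=CC[C@@H]2C(C)(C)[C@H](O[Si](C)(C)C(C)(C)C)CC[C@]2(C)[C@H]1CC[C@H]1C=C(O[Li])C[C@@H]2C(C)(C)[C@H](O[Si](C)(C)C(C)(C)C)CC[C@@]21C | intermediate
24 | (3R,5S,9S,10R,13S,14S,17S,18R,21R)-3,21-bis[(tert-butyldimethylsilyl)oxy]-8,14-secogammacer-7-en-15-one | CC1=CC[C@@H]2C(C)(C)[C@H](O[Si](C)(C)C(C)(C)C)CC[C@]2(C)[C@H]1CC[C@H]1[C@H](C)C(=O)C[C@@H]2C(C)(C)[C@H](O[Si](C)(C)C(C)(C)C)CC[C@@]21C | intermediate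
25 | (3R,5S,9S,10R,13S,14S,17S,18R,21R)-3,21-dihydroxy-8,14-secogammacer-7-en-15-one | CC1=CC[C@@H]2C(C)(C)[C@H](O)CC[C@]2(C)[C@H]1CC[C@H]1[C@H](C)C(=O)C[C@@H]2C(C)(C)[C@H](O)CC[C@@]21C | intermediate
26 | C15 hydrazone of 25 (not isolated) | CC1=CC[C@@H]2C(C)(C)[C@H](O)CC[C@]2(C)[C@H]1CC[C@H]1[C@H](C)C(=NN)C[C@@H]2C(C)(C)[C@H](O)CC[C@@]21C | intermediate
27 | (3R,5S,9S,10R,13S,14R,17S,18R,21R)-8,14-secogammacer-7-ene-3,21-diol (CNP0194061.2) | CC1=CC[C@@H]2C(C)(C)[C@H](O)CC[C@]2(C)[C@H]1CC[C@H]1[C@H](C)CC[C@@H]2C(C)(C)[C@H](O)CC[C@@]21C | target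

Total step count: 15. Longest linear sequence: 15 steps (steps 1–5 to enone 9, steps 6–12 to Grignard reagent 19, then steps 13–15); enone 9 is used twice.

Steps most likely to fail

Step 13. After the conjugate addition, the C14 lithium enolate may exchange protons with the methylated ketone as it forms, so that methylation spreads to C16 or occurs twice, or O-alkylation may compete. The fallback brings the methyl group in with the acceptor and makes the union a two-component reaction. It sets out from 19 and the 14-methyl enone 11: alkylcopper 21, made from 19 as before, would be added under the same chlorosilane activation to 11 to give the tetrasubstituted silyl enol ether F1. Methanolysis with K2CO3 in MeOH would release the ketone, and any 13,14-cis ketone F2 formed on protonation should equilibrate under these conditions to the diequatorial trans ketone. The fallback comes back to the route at 24.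

Step 4. The tertiary radical may be intercepted by a second titanium centre before it cyclises (β-hydride elimination to an allylic alcohol, or simple reduction), and the dienone carbonyl may itself be reduced by the low-valent metal. The fallback generates the same radical without a metal reductant. It sets out from 7: acid-promoted opening of the epoxide at the tertiary carbon with 48% aq. HBr in THF at −20 °C would give bromohydrin F3 with C21 untouched. Bromine abstraction with tris(trimethylsilyl)silane and azobisisobutyronitrile in toluene at 80 °C under slow addition would then form the radical, which cyclises through the same chair arrangement and is reduced by the silane. The fallback comes back to the route at 8.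

Step 8. The α-methylated enone 11, whose β-carbon is also neopentyl, may accept the vinyl group too slowly, so that 1,2-addition or enolisation by the Grignard reagent takes over. The fallback adds the vinyl group to the more reactive unmethylated enone and introduces the methyl group by enolate alkylation instead of cross-coupling. It sets out from 9: copper-catalysed vinyl addition with Me3SiCl would give silyl enol ether F4, MeLi would release lithium enolate F5, and iodomethane would give the trans 3-methyl-4-vinyl ketone F6. Equilibrating silylation of F6 (Me3SiCl, NaI, Et3N, MeCN) should favour the more substituted enol ether. The fallback comes back to the route at 12, which is carried on to 14 as in step 8.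

Further compounds
F1 | step 13 | (3R,5S,9S,10R,13R,17S,18S,21R)-3,21-bis[(tert-butyldimethylsilyl)oxy]-15-[(trimethylsilyl)oxy]-8,14-secogammacera-7,14-diene | CC1=CC[C@@H]2C(C)(C)[C@H](O[Si](C)(C)C(C)(C)C)CC[C@]2(C)[C@H]1CC[C@H]1C(C)=C(O[Si](C)(C)C)C[C@@H]2C(C)(C)[C@H](O[Si](C)(C)C(C)(C)C)CC[C@@]21C
F2 | step 13 | (3R,5S,9S,10R,13S,14R,17S,18R,21R)-3,21-bis[(tert-butyldimethylsilyl)oxy]-8,14-secogammacer-7-en-15-one (13,14-cis epimer of 24) | CC1=CC[C@@H]2C(C)(C)[C@H](O[Si](C)(C)C(C)(C)C)CC[C@]2(C)[C@H]1CC[C@H]1[C@@H](C)C(=O)C[C@@H]2C(C)(C)[C@H](O[Si](C)(C)C(C)(C)C)CC[C@@]21C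
F3 | step 4 | 4-[(3R)-4-bromo-3-hydroxy-4-methylpentyl]-4-methylcyclohexa-2,5-dien-1-one | CC(C)(Br)[C@H](O)CCC1(C)C=CC(=O)C=C1
F4 | step 8 | (4S,4aR,7R,8aS)-7-[(tert-butyldimethylsilyl)oxy]-4-ethenyl-4a,8,8-trimethyl-2-[(trimethylsilyl)oxy]-1,4,4a,5,6,7,8,8a-octahydronaphthalene | C=C[C@H]1C=C(O[Si](C)(C)C)C[C@@H]2C(C)(C)[C@H](O[Si](C)(C)C(C)(C)C)CC[C@@]21C
F5 | step 8 | lithium (4S,4aR,7R,8aS)-7-[(tert-butyldimethylsilyl)oxy]-4-ethenyl-4a,8,8-trimethyl-1,4,4a,5,6,7,8,8a-octahydronaphthalen-2-olate | C=C[C@H]1C=C(O[Li])C[C@@H]2C(C)(C)[C@H](O[Si](C)(C)C(C)(C)C)CC[C@@]21C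
F6 | step 8 | (3S,4S,4aR,7R,8aS)-7-[(tert-butyldimethylsilyl)oxy]-4-ethenyl-3,4a,8,8-tetramethyl-3,4,4a,5,6,7,8,8a-octahydronaphthalen-2(1H)-one (methyl trans to vinyl) | C=C[C@H]1[C@H](C)C(=O)C[C@@H]2C(C)(C)[C@H](O[Si](C)(C)C(C)(C)C)CC[C@@]21C
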